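The earlier runs and the new flask are simulated from invented constants; the scatter is artificial.

A straight rise of target invites a mistake: reading its slope as a property of the catalyst and carrying it unchanged to a leaner flask.

all flasks: free catalyst 0.00600 M

| charge | starting material | coupling partner | target | time |
|---|---|---|---|---|
| north | 0.600 M | 0.900 M |  |  |
| north-west | 0.600 M | 0.900 M | 0.180 M |  |
| east | 0.600 M | 0.450 M |  |  |
| west | 0.300 M | 0.450 M |  | 20 min |

- north run (time / min: [target] / M): 0.72: 0.002; 2.2: 0.029; 4.2: 0.040; 6.6: 0.085; 9.4: 0.112; 13: 0.156; 16: 0.201; 20: 0.263
- north-west run (time / min: [target] / M): 0.72: 0.193; 2.2: 0.213; 4.2: 0.242; 6.6: 0.261; 9.4: 0.303; 13: 0.333; 16: 0.385; 20: 0.431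
- east run (time / min: [target] / M): 0.72: 0.003; 2.2: 0.038; 4.2: 0.057; 6.6: 0.091; 9.4: 0.120; 13: 0.158; 16: 0.199; 20: 0.243

(each reading ± 0.006 M)

- the power of [coupling partner] that the first rate follows, about the charge of the north run; measure it at two percent of starting material made into target
- target in the west run at 20 min, as a share of the starting material charged

- Overall: starting material + coupling partner -> target, with free catalyst as catalyst.
- Constant volume, constant temperature.
- The analysis sees a species whether free or bound.
- An order is taken over about fifteen percent of the charge, up and down.

I count turnovers. From the north run's reading of 0.085 M at 6.6 min on 0.00600 M of free catalyst I get 2.15 min⁻¹ for the turnover frequency f, the target made per minute per catalyst charged. A second way uses the last north reading by itself: 0.263 M at 20 min is 43.8 turnovers, or 2.19 min⁻¹. The two agree within that reading's scatter of 0.0500 min⁻¹. The north-west run, counting target made beyond its charge, gives 2.09 min⁻¹ at its last reading, and I read no clear effect of added target from that gap.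

The east run carries half the coupling partner of the north run, and at 6.6 min it reads 0.091 M against the north 0.085 M. Over that wide step I read an order in coupling partner of −0.0984, with a scatter of about 0.144. Here the two ways part: the early reading gives 2.30 min⁻¹ for the east run, while its last reading gives 2.03 min⁻¹, which is lower. For a count over 20 min the early figure is the one that cheats: it stops at 6.6 min, while the last reading spans the east run up to 20 min.

In the west run the starting material is the limiting reagent, and its charge amounts to 50.0 turnovers. Holding f for 20 min counts off 85.9% of that charge. Scaled by the ratio of the two ways in the east run, which holds the same charge of coupling partner as the west run, this gives my own figure of 75.7%.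

The forecast gives −0.15 and 75%: “Saturation falloff at low starting material and low partner should cut this to about 75%”. Its share stands below mine, and its order is lower than mine.

    free catalyst + starting material → catalyst-substrate complex (42.42 M⁻¹ min⁻¹)
    catalyst-substrate complex + coupling partner → loaded catalyst (363.6 M⁻¹ min⁻¹)
    loaded catalyst → target + free catalyst (8.220 min⁻¹)
    free catalyst + starting material ⇌ idle catalyst-substrate complex, settled at all times (12.70 M⁻¹)

The flask gives an order of 0.0068 and, for the west run, 70.1%, below my figure. That share is 35.1 turnovers, an average f of 1.75 min⁻¹, lower than the 2.15 min⁻¹ read in the north run. The main reason is the pairing of free catalyst and starting material to idle catalyst-substrate complex: the west run without that pairing reaches 96.8%, or 48.4 turnovers, so the pairing costs the west run 13.3 turnovers.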